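The readings come from a simulation from invented constants; scatter was added.

| setting | south-east | south-west | north-east | south | north |
|---|---|---|---|---|---|
| substrate | 0.0800 M | 0.0320 M | 0.0800 M | 0.0400 M | 0.0800 M |
| partner | 0.200 M | 0.152 M | 0.400 M | 0.200 M | 1.30 M |
| free catalyst | 4.00 × 10⁻⁴ M | 4.00 × 10⁻⁴ M | 4.00 × 10⁻⁴ M | 4.00 × 10⁻⁴ M | 4.00 × 10⁻⁴ M |
| time |  |  |  |  | 62 min |

- south-east run (time / min: [target] / M): 10: 0.0101; 21: 0.0199; 31: 0.0287; 41: 0.0360; 52: 0.0436; 62: 0.0504
- south-west run (time / min: [target] / M): 10: 0.0056; 21: 0.0108; 31: 0.0136; 41: 0.0180; 52: 0.0209; 62: 0.0230
- north-east run (time / min: [target] / M): 10: 0.0136; 21: 0.0274; 31: 0.0382; 41: 0.0485; 52: 0.0565; 62: 0.0627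
- south run (time / min: [target] / M): 10: 0.0067; 21: 0.0134; 31: 0.0185; 41: 0.0235; 52: 0.0272; 62: 0.0308

(standard deviation of a reading: 4 × 10⁻⁴ M)

- Overall: substrate + partner -> target, with free catalyst as catalyst.
- Constant volume, constant temperature.
- The analysis sees a species whether free or bound.
- An order is taken over about fifteen percent of the charge, up and down.

1. the power of [substrate] that the first rate follows, about the charge of the south-east run; measure it at two percent of substrate made into target (one fixed amount of target, the same in the runs compared)
2. the power of [partner] that the first rate follows, about the charge of the south-east run; measure it at two percent of substrate made into target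
3. the south-west run starts with 0.0480 M less of substrate and of partner than the south-east run, and with no target. Compared where both hold the same amount of substrate, once fifteen percent of what the south-west run was charged with has turned into target, is the south-west run faster, slower or alike (within a tenth)?
4. target in the north run at 62 min, as a share of the substrate charged

1. Early on, the south-east run makes target at a nearly steady pace: 0.00101 M/min over its first 10 min.

2. At that same time the north-east run, with twice the partner, reads 1.35 times as much, so we take the pace to follow partner to the power 0.429. The south run, with half the substrate, gives a substrate power of 0.592. Both are rough readings taken over a wider span than the one asked.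

3. For the north run we raise the south-east pace by the partner ratio to that power. Then 1.75 is its drain number, the first pace times the time allowed over the substrate charged, a Damköhler number. It counts how many charges the first pace, held over the whole time, adds up to.

4. Now let the pace follow the substrate left, with partner held steady. Integrating, the share left is one minus (one minus the order) times the drain number, all raised to one over (one minus the order). Our reckoning for the north run is therefore 95.3% made.

5. Is one number enough? The south-east run has a drain number of 0.783, which gives 61.1%, and its last reading is 63.0%. The south-west run has 1.08, which gives 75.9% against a reading of 71.9%, but its first reading carries a scatter of 7.14%. So in these two runs the number comes near the share made; we draw from it no answer to the same-substrate question.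

6. The forecast gave a substrate power of 0.47, a partner power of 0.53, the south-west run slower, and 83% for the north run, on the grounds that “All the orders are fractional, which points to saturation in both reactants.” Its share for the north run is lower than ours.

7. The simulation gives a substrate power of 0.41, a partner power of 0.46, the south-west run alike (its rate over that of the south-east run is 1.0), and 96.5% for the north run.

    free catalyst + substrate ⇌ catalyst-substrate complex, settled at all times (15.30 /M)
    catalyst-substrate complex + partner ⇌ ternary complex, settled at all times (14.30 /M)
    ternary complex → target + free catalyst (26.34 /min)
    free catalyst + impurity → spent catalyst
    2 partner ⇌ idle reagent dimer, settled at all times (266.0 /M)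

A drain number of 1.75 carries nearly all of the north run's charge through, 96.5% against our 95.3%. On a second flask, the south run, the same curve puts target at half the substrate charged at 36.0 min, and the south run reaches it at 33.2 min. The substrate order of 0.41 is held up by partner pairing into idle reagent dimer: with that association taken away, the south-east charge shows an order of 0.18.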